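**Retrosynthetic overview**

1. The strategy rests on ring A (C1–C2(=O)–C3=C4–C4a(OH)–C8a): it is treated as a cyclohexa-2,4(4a)-diene whose six carbons pair off as alkyne C2≡C3 (C3 already bonded to quaternary C1' of ring C), alkyne C4≡C4a and alkene C8a=C1.
2. Key disconnection: a rhodium-catalysed (2+2+2) cycloaddition of the 1,7-enyne 16 with the ring C acetylene 8 forms C4a–C8a (ring B), then C1–C2 and C3–C4 (ring A), and sets quaternary C8a.
3. After it: the C8 silyl ether becomes ketone and then vinyl bromide; singlet-oxygen (4+2) across C2/C4a with Kornblum–DeLaMare opening gives the γ-hydroxy enone; a hydroxyl-directed hydrogenation leaves the equatorial C8 bromide; desilylation ends the route.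
4. Before it: 8 comes from (1R)-camphanic acid (C1' from the chiral pool, C3'–Br by CBS reduction and Appel inversion); 16 comes from geraniol (Sharpless epoxidation sets C5, Shi epoxidation sets the C8 oxygen).
5. Order of rings: ring C (chiral pool), then ring B and ring A in the same step.

Key step: step 14

Remarks on the chemistry:
- Decalin atoms are numbered C1–C8a as in the target and ring C atoms are primed, also in names where IUPAC rules would renumber; the α face is the face of the C8a methyl.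
- (1R)-(+)-Camphanic acid, geraniol, D-(−)-diethyl tartrate and the L-fructose-derived Shi ketone are taken as purchasable.
- The C8 oxygen stereocentre of 16 only steers the formation of C8a and is erased at ketone 19.

**Ring C alkyne**

Step 1
Reactants: 1 (1R,4S)-4,7,7-trimethyl-3-oxo-2-oxabicyclo[2.2.1]heptane-1-carboxylic acid [(1R)-(+)-camphanic acid]
Product: 3 (S)-1,2,2-trimethyl-3-oxocyclopentane-1-carboxylic acid, via dipotassium hydroxy-dicarboxylate 2 (not isolated)
Conditions: KOH, H2O, 90 °C; then KMnO4, 0 °C → rt; HCl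
Reagents that add atoms: potassium hydroxide, [K+].[OH-]
Why: Saponification of the lactone gives a tertiary α-hydroxy carboxylate that alkaline permanganate should cleave by oxidative decarboxylation to the nor-ketone, the quaternary C1' being untouched and unreacted 2 returning to 1 on acidification.

Step 2
Reactants: 3 (S)-1,2,2-trimethyl-3-oxocyclopentane-1-carboxylic acid
Product: 4 (3S)-3-(hydroxymethyl)-2,2,3-trimethylcyclopentan-1-ol (both C1 epimers)
Conditions: LiAlH4, THF, 0 °C → reflux; aqueous work-up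
Reagents that add atoms: none
Why: Exhaustive hydride reduction of acid and ketone is reliable, and the carbinol configuration does not matter because step 3 re-oxidises it.

Step 3
Reactants: 4 (3S)-3-(hydroxymethyl)-2,2,3-trimethylcyclopentan-1-ol
Product: 5 (S)-1,2,2-trimethyl-3-oxocyclopentane-1-carbaldehyde
Conditions: (COCl)2, DMSO, CH2Cl2, −78 °C; Et3N, −78 °C → rt
Reagents that add atoms: none
Why: In the Swern oxidation both hydroxyls are activated before base is added, so the cis epimer cannot close to a lactol, and the aldehyde on quaternary C1' has no α-hydrogen to lose.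

Step 4
Reactants: 5 (S)-1,2,2-trimethyl-3-oxocyclopentane-1-carbaldehyde
Product: 6 (R)-3-ethynyl-2,2,3-trimethylcyclopentan-1-one
Conditions: dimethyl (1-diazo-2-oxopropyl)phosphonate, K2CO3, MeOH, 0 °C → rt
Reagents that add atoms: dimethyl (1-diazo-2-oxopropyl)phosphonate, CC(=O)C(=[N+]=[N-])P(=O)(OC)OC
Why: The Ohira–Bestmann (Seyferth–Gilbert) homologation converts the non-enolisable aldehyde into the terminal alkyne, while the hindered ketone next to CMe2 should not react under carbonate/methanol conditions.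

Step 5
Reactants: 6 (R)-3-ethynyl-2,2,3-trimethylcyclopentan-1-one
Product: 7 (1S,3R)-3-ethynyl-2,2,3-trimethylcyclopentan-1-ol
Conditions: (R)-2-methyl-CBS-oxazaborolidine (0.2 equiv), catecholborane, toluene, −78 °C
Reagents that add atoms: none
Why: In this Corey–Bakshi–Shibata reduction the catalyst tells the quaternary CMe2 flank from the CH2 flank, so the (S)-carbinol (OH trans to ethynyl) should form under reagent control, and catecholborane at −78 °C leaves the alkyne alone.

Step 6
Reactants: 7 (1S,3R)-3-ethynyl-2,2,3-trimethylcyclopentan-1-ol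
Product: 8 (1R,3R)-3-bromo-1-ethynyl-1,2,2-trimethylcyclopentane
Conditions: PPh3, CBr4, CH2Cl2, 0 °C → rt
Reagents that add atoms: tetrabromomethane, BrC(Br)(Br)Br
Why: The Appel reaction displaces the alkoxyphosphonium by bromide with inversion, which turns the trans alcohol into the required cis (3'R) bromide; substitution at a cyclopentyl carbon is feasible even next to CMe2.

**Enyne**

Step 7
Reactants: 9 geraniol [(2E)-3,7-dimethylocta-2,6-dien-1-ol]
Product: 10 [(2R,3R)-3-methyl-3-(4-methylpent-3-en-1-yl)oxiran-2-yl]methanol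
Conditions: Ti(OiPr)4, D-(−)-diethyl tartrate, tBuOOH, 4 Å MS, CH2Cl2, −20 °C
Reagents that add atoms: tert-butyl hydroperoxide, CC(C)(C)OO
Why: Sharpless asymmetric epoxidation touches only the allylic alcohol alkene, and the D-tartrate ligand delivers oxygen to the face that gives the (2R,3R)-epoxide, which fixes the future C5.

Step 8
Reactants: 10 [(2R,3R)-3-methyl-3-(4-methylpent-3-en-1-yl)oxiran-2-yl]methanol
Product: 11 (2R,3S)-3-(chloromethyl)-2-methyl-2-(4-methylpent-3-en-1-yl)oxirane
Conditions: PPh3, CCl4, NaHCO3, reflux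
Reagents that add atoms: tetrachloromethane, ClC(Cl)(Cl)Cl
Why: Appel chlorination of the primary alcohol under buffered conditions leaves the epoxide and its two stereocentres intact.

Step 9
Reactants: 11 (2R,3S)-3-(chloromethyl)-2-methyl-2-(4-methylpent-3-en-1-yl)oxirane
Product: 12 (R)-3,7-dimethyloct-6-en-1-yn-3-ol
Conditions: n-BuLi (3.5 equiv), THF, −40 → 0 °C; H2O
Reagents that add atoms: none
Why: Base-induced eliminative opening of the 2,3-epoxy chloride followed by dehydrochlorination gives the terminal propargylic alcohol, and the C–O bond at the tertiary carbon is never broken, so its configuration is retained.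

Step 10
Reactants: 12 (R)-3,7-dimethyloct-6-en-1-yn-3-ol
Product: 13 (R)-tert-butyl[(3,7-dimethyloct-6-en-1-yn-3-yl)oxy]dimethylsilane
Conditions: TBSOTf, 2,6-lutidine, CH2Cl2, 0 °C
Reagents that add atoms: tert-butyldimethylsilyl trifluoromethanesulfonate, CC(C)(C)[Si](C)(C)OS(=O)(=O)C(F)(F)F
Why: The silyl triflate silylates the tertiary propargylic alcohol, which prevents cyclisation onto the later epoxide and removes the hydrogen-bond donor that could misdirect singlet oxygen and the iridium catalyst.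

Step 11
Reactants: 13 (R)-tert-butyl[(3,7-dimethyloct-6-en-1-yn-3-yl)oxy]dimethylsilane
Product: 14 tert-butyl({(3R)-5-[(2S)-3,3-dimethyloxiran-2-yl]-3-methylpent-1-yn-3-yl}oxy)dimethylsilane
Conditions: ent-Shi ketone (L-fructose-derived, 0.3 equiv), Oxone (2KHSO5·KHSO4·K2SO4), K2CO3, Bu4NHSO4, MeCN/dimethoxymethane/aq. Na2B4O7, 0 °C
Reagents that add atoms: potassium peroxymonosulfate, [K+].[O-]S(=O)(=O)OO
Why: In the Shi epoxidation the chiral dioxirane epoxidises the trisubstituted alkene through a spiro transition state, the L-series ketone giving the (S)-configured secondary carbon, and the alkyne is inert to dioxiranes.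

Step 12
Reactants: 14 tert-butyl({(3R)-5-[(2S)-3,3-dimethyloxiran-2-yl]-3-methylpent-1-yn-3-yl}oxy)dimethylsilane
Product: 15 (3S,6R)-6-(tert-butyldimethylsilyloxy)-2,6-dimethyloct-1-en-7-yn-3-ol
Conditions: LDA (3.5 equiv), Et2O, 0 °C → reflux; H2O
Reagents that add atoms: none
Why: Lithium amide-promoted isomerisation of the epoxide to the allylic alcohol removes a methyl proton in a syn β-elimination and keeps the secondary C–O bond, so the carbinol stays (S); the acetylide formed by the first equivalent of base is inert.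

Step 13
Reactants: 15 (3S,6R)-6-(tert-butyldimethylsilyloxy)-2,6-dimethyloct-1-en-7-yn-3-ol
Product: 16 (3R,6S)-3-(tert-butyldimethylsilyloxy)-3,7-dimethyl-6-(triethylsilyloxy)oct-7-en-1-yne
Conditions: TESCl, imidazole, DMF, 0 °C
Reagents that add atoms: chlorotriethylsilane, CC[Si](Cl)(CC)CC
Why: Silylation of the secondary allylic alcohol blocks rhodium-mediated isomerisation of the allylic alcohol and gives a group that can later be removed in the presence of the tertiary TBS ether.

**Key step and endgame**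

Step 14
Reactants: 16 (3R,6S)-3-(tert-butyldimethylsilyloxy)-3,7-dimethyl-6-(triethylsilyloxy)oct-7-en-1-yne; 8 (1R,3R)-3-bromo-1-ethynyl-1,2,2-trimethylcyclopentane
Product: 17 (5R,8S,8aS)-3-[(1R,3R)-3-bromo-1,2,2-trimethylcyclopentyl]-5-(tert-butyldimethylsilyloxy)-5,8a-dimethyl-8-(triethylsilyloxy)-1,5,6,7,8,8a-hexahydronaphthalene
Conditions: [Rh(cod)2]BF4 (10 mol %), BINAP (10 mol %, matched enantiomer), H2 then argon (cod removed); 8 (3 equiv); 16 added over 6 h; ClCH2CH2Cl, 60 °C
Reagents that add atoms: none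
Why: Proposed new method: cationic monovalent rhodium binds the alkyne and the 1,1-disubstituted alkene of 16 and couples them oxidatively to a trivalent rhodacyclopentene (Rh–C4=C4a–C8a–C1), which closes ring B through the C4a–C8a bond in the exo sense at both π-systems; alkyne 8 then inserts and reductive elimination closes ring A as the second six-membered ring through C1–C2 and C3–C4, the quaternary C8a preventing aromatisation. The closest known reaction type is the rhodium/BINAP-catalysed (2+2+2) cycloaddition of 1,6-enynes bearing 1,1-disubstituted alkenes with alkynes, which gives bicyclic cyclohexadienes with a quaternary ring-fusion carbon; the 1,7-tether and the tert-alkyl acetylene are the untested extensions, and the fully substituted C5 in the tether should favour the six-membered closure. The only new stereocentre, C8a, is set in a chair-like ring B of the metallacycle in which C1 must lie in the plane of the C4=C4a bond, so the C8a methyl is axial: the chair with C8–OTES and C5–Me equatorial and only C5–OTBS axial leads to the required (8aS) isomer, whereas the epimer would need the C8 silyl ether axial and a syn-diaxial C5–Me/C8a–Me pair; the BINAP antipode that reinforces this substrate bias is the one to keep. The step needs cross- over homo-trimerisation, which slow addition of 16 to an excess of the hindered, slowly self-reacting 8 should secure, and it needs the cyclopentyl group at C3: the alkyne CH should bond to the neopentyl C1 beside quaternary C8a and the substituted carbon to the unhindered vinylic C4, which puts the tert-alkyl group at the one ring position flanked by two CH groups.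

Step 15
Reactants: 17 (5R,8S,8aS)-3-[(1R,3R)-3-bromo-1,2,2-trimethylcyclopentyl]-5-(tert-butyldimethylsilyloxy)-5,8a-dimethyl-8-(triethylsilyloxy)-1,5,6,7,8,8a-hexahydronaphthalene
Product: 18 (5R,8S,8aS)-3-[(1R,3R)-3-bromo-1,2,2-trimethylcyclopentyl]-5-(tert-butyldimethylsilyloxy)-5,8a-dimethyl-1,5,6,7,8,8a-hexahydronaphthalen-8-ol
Conditions: HF·pyridine, pyridine, THF, 0 °C
Reagents that add atoms: none
Why: Buffered fluoride cleaves the secondary triethylsilyl ether much faster than the tertiary TBS ether, and the excess pyridine protects the acid-sensitive diene.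

Step 16
Reactants: 18 (5R,8S,8aS)-3-[(1R,3R)-3-bromo-1,2,2-trimethylcyclopentyl]-5-(tert-butyldimethylsilyloxy)-5,8a-dimethyl-1,5,6,7,8,8a-hexahydronaphthalen-8-ol
Product: 19 (5R,8aS)-3-[(1R,3R)-3-bromo-1,2,2-trimethylcyclopentyl]-5-(tert-butyldimethylsilyloxy)-5,8a-dimethyl-5,6,7,8a-tetrahydronaphthalen-8(1H)-one
Conditions: Dess–Martin periodinane, NaHCO3, CH2Cl2, 0 °C → rt
Reagents that add atoms: none
Why: Dess–Martin oxidation of the hindered secondary alcohol is neutral and leaves the diene alone, and the β,γ-unsaturated ketone cannot move into conjugation because C8a is quaternary.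

Step 17
Reactants: 19 (5R,8aS)-3-[(1R,3R)-3-bromo-1,2,2-trimethylcyclopentyl]-5-(tert-butyldimethylsilyloxy)-5,8a-dimethyl-5,6,7,8a-tetrahydronaphthalen-8(1H)-one
Product: 21 (5R,8aS)-8-bromo-3-[(1R,3R)-3-bromo-1,2,2-trimethylcyclopentyl]-5-(tert-butyldimethylsilyloxy)-5,8a-dimethyl-1,5,6,8a-tetrahydronaphthalene, via hydrazone 20 (not isolated)
Conditions: N2H4·H2O, Et3N, EtOH, 70 °C (argon); then NBS, 1,1,3,3-tetramethylguanidine, CH2Cl2, −20 → 0 °C (inverse addition)
Reagents that add atoms: hydrazine hydrate, NN.O (its nitrogens stay only in 20); N-bromosuccinimide, O=C1CCC(=O)N1Br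
Why: In this Barton vinyl halide synthesis the hydrazone is oxidised through the diazo compound and an α-bromo diazonium ion that loses N2 and the only available β-proton (at C7), which should give the C7=C8 vinyl bromide, a sequence that works on ketones flanked by a quaternary carbon and is much faster than bromination of the diene at low temperature with base present.

Step 18
Reactants: 21 (5R,8aS)-8-bromo-3-[(1R,3R)-3-bromo-1,2,2-trimethylcyclopentyl]-5-(tert-butyldimethylsilyloxy)-5,8a-dimethyl-1,5,6,8a-tetrahydronaphthalene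
Product: 23 (4aR,5R,8aS)-8-bromo-3-[(1R,3R)-3-bromo-1,2,2-trimethylcyclopentyl]-5-(tert-butyldimethylsilyloxy)-4a-hydroxy-5,8a-dimethyl-4a,5,6,8a-tetrahydronaphthalen-2(1H)-one, via endoperoxide 22 (not isolated)
Conditions: O2, tetraphenylporphyrin (cat.), visible light, CH2Cl2, −30 °C; then Et3N, 0 °C → rt
Reagents that add atoms: dioxygen, O=O
Why: Singlet oxygen should add (4+2) across C2/C4a of the cisoid ring A diene on the β face, opposite the axial C8a methyl and the axial C5 silyl ether (as with steroidal 2,4-dienes), which sets C4a (R), and the Kornblum–DeLaMare rearrangement then removes the only hydrogen α to the peroxide (at C2) to give the C2 ketone and the C4a alcohol; the electron-poor vinyl bromide is inert to singlet oxygen.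

Step 19
Reactants: 23 (4aR,5R,8aS)-8-bromo-3-[(1R,3R)-3-bromo-1,2,2-trimethylcyclopentyl]-5-(tert-butyldimethylsilyloxy)-4a-hydroxy-5,8a-dimethyl-4a,5,6,8a-tetrahydronaphthalen-2(1H)-one
Product: 24 (4aR,5R,8S,8aS)-8-bromo-3-[(1R,3R)-3-bromo-1,2,2-trimethylcyclopentyl]-5-(tert-butyldimethylsilyloxy)-4a-hydroxy-5,8a-dimethyl-4a,5,6,7,8,8a-hexahydronaphthalen-2(1H)-one
Conditions: H2 (1 atm), [Ir(cod)(PCy3)(py)]PF6 (Crabtree's catalyst, 15 mol %), CH2Cl2, rt
Reagents that add atoms: none
Why: In this hydroxyl-directed homogeneous hydrogenation the β-oriented C4a hydroxyl (homoallylic to C7=C8) binds iridium and delivers H2 to the β face, which is also the face opposite the axial C8a methyl, so hydrogen enters C8 axially and the bromide is left equatorial (8S); the five-membered O–C4a–C8a–C8–Ir chelate puts the metal on the bromine-bearing carbon, which avoids β-bromide elimination, and the electron-poor C3=C4 alkene, flanked by quaternary C1' and C4a, should be spared.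

Step 20
Reactants: 24 (4aR,5R,8S,8aS)-8-bromo-3-[(1R,3R)-3-bromo-1,2,2-trimethylcyclopentyl]-5-(tert-butyldimethylsilyloxy)-4a-hydroxy-5,8a-dimethyl-4a,5,6,7,8,8a-hexahydronaphthalen-2(1H)-one
Product: 25 (4aR,5R,8S,8aS)-8-bromo-3-[(1R,3R)-3-bromo-1,2,2-trimethylcyclopentyl]-4a,5-dihydroxy-5,8a-dimethyl-4a,5,6,7,8,8a-hexahydronaphthalen-2(1H)-one (CNP0216929.1)
Conditions: HF (48 % aq.), MeCN, 0 °C → rt
Reagents that add atoms: none
Why: Acidic fluoride removes the tertiary TBS ether without forming the C5 alkoxide, which could trigger a vinylogous retro-aldol cleavage, and without base that could eliminate the secondary bromides.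

**Compound list**

1 | (1R,4S)-4,7,7-trimethyl-3-oxo-2-oxabicyclo[2.2.1]heptane-1-carboxylic acid, (1R)-(+)-camphanic acid | CC1(C)[C@@]2(C(=O)O)CC[C@]1(C)C(=O)O2 | starting material
2 | dipotassium (1S,3R)-3-hydroxy-1,2,2-trimethylcyclopentane-1,3-dicarboxylate | CC1(C)[C@@](O)(C(=O)[O-])CC[C@]1(C)C(=O)[O-].[K+].[K+] | intermediate
3 | (S)-1,2,2-trimethyl-3-oxocyclopentane-1-carboxylic acid | CC1(C)C(=O)CC[C@]1(C)C(=O)O | intermediate
4 | (3S)-3-(hydroxymethyl)-2,2,3-trimethylcyclopentan-1-ol, both C1 epimers | CC1(C)C(O)CC[C@]1(C)CO | intermediate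
5 | (S)-1,2,2-trimethyl-3-oxocyclopentane-1-carbaldehyde | CC1(C)C(=O)CC[C@]1(C)C=O | intermediate
6 | (R)-3-ethynyl-2,2,3-trimethylcyclopentan-1-one | CC1(C)C(=O)CC[C@]1(C)C#C | intermediate
7 | (1S,3R)-3-ethynyl-2,2,3-trimethylcyclopentan-1-ol | CC1(C)[C@@H](O)CC[C@]1(C)C#C | intermediate
8 | (1R,3R)-3-bromo-1-ethynyl-1,2,2-trimethylcyclopentane | CC1(C)[C@H](Br)CC[C@]1(C)C#C | intermediate
9 | geraniol, (2E)-3,7-dimethylocta-2,6-dien-1-ol | OC/C=C(\C)CCC=C(C)C | starting material
10 | [(2R,3R)-3-methyl-3-(4-methylpent-3-en-1-yl)oxiran-2-yl]methanol | OC[C@H]1O[C@]1(C)CCC=C(C)C | intermediate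
11 | (2R,3S)-3-(chloromethyl)-2-methyl-2-(4-methylpent-3-en-1-yl)oxirane | ClC[C@H]1O[C@]1(C)CCC=C(C)C | intermediate
12 | (R)-3,7-dimethyloct-6-en-1-yn-3-ol | C#C[C@](C)(O)CCC=C(C)C | intermediate
13 | (R)-tert-butyl[(3,7-dimethyloct-6-en-1-yn-3-yl)oxy]dimethylsilane | C#C[C@](C)(O[Si](C)(C)C(C)(C)C)CCC=C(C)C | intermediate
14 | tert-butyl({(3R)-5-[(2S)-3,3-dimethyloxiran-2-yl]-3-methylpent-1-yn-3-yl}oxy)dimethylsilane | C#C[C@](C)(O[Si](C)(C)C(C)(C)C)CC[C@@H]1OC1(C)C | intermediate
15 | (3S,6R)-6-(tert-butyldimethylsilyloxy)-2,6-dimethyloct-1-en-7-yn-3-ol | C#C[C@](C)(O[Si](C)(C)C(C)(C)C)CC[C@H](O)C(C)=C | intermediate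
16 | (3R,6S)-3-(tert-butyldimethylsilyloxy)-3,7-dimethyl-6-(triethylsilyloxy)oct-7-en-1-yne | C#C[C@](C)(O[Si](C)(C)C(C)(C)C)CC[C@H](O[Si](CC)(CC)CC)C(C)=C | intermediate
17 | (5R,8S,8aS)-3-[(1R,3R)-3-bromo-1,2,2-trimethylcyclopentyl]-5-(tert-butyldimethylsilyloxy)-5,8a-dimethyl-8-(triethylsilyloxy)-1,5,6,7,8,8a-hexahydronaphthalene | CC1(C)[C@H](Br)CC[C@]1(C)C1=CC[C@]2(C)[C@@H](O[Si](CC)(CC)CC)CC[C@@](C)(O[Si](C)(C)C(C)(C)C)C2=C1 | intermediate
18 | (5R,8S,8aS)-3-[(1R,3R)-3-bromo-1,2,2-trimethylcyclopentyl]-5-(tert-butyldimethylsilyloxy)-5,8a-dimethyl-1,5,6,7,8,8a-hexahydronaphthalen-8-ol | CC1(C)[C@H](Br)CC[C@]1(C)C1=CC[C@]2(C)[C@@H](O)CC[C@@](C)(O[Si](C)(C)C(C)(C)C)C2=C1 | intermediate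
19 | (5R,8aS)-3-[(1R,3R)-3-bromo-1,2,2-trimethylcyclopentyl]-5-(tert-butyldimethylsilyloxy)-5,8a-dimethyl-5,6,7,8a-tetrahydronaphthalen-8(1H)-one | CC1(C)[C@H](Br)CC[C@]1(C)C1=CC[C@]2(C)C(=O)CC[C@@](C)(O[Si](C)(C)C(C)(C)C)C2=C1 | intermediate
20 | 8-hydrazone of 19, (5R,8aS)-3-[(1R,3R)-3-bromo-1,2,2-trimethylcyclopentyl]-5-(tert-butyldimethylsilyloxy)-8-hydrazinylidene-5,8a-dimethyl-1,5,6,7,8,8a-hexahydronaphthalene | CC1(C)[C@H](Br)CC[C@]1(C)C1=CC[C@]2(C)C(=NN)CC[C@@](C)(O[Si](C)(C)C(C)(C)C)C2=C1 | intermediate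
21 | (5R,8aS)-8-bromo-3-[(1R,3R)-3-bromo-1,2,2-trimethylcyclopentyl]-5-(tert-butyldimethylsilyloxy)-5,8a-dimethyl-1,5,6,8a-tetrahydronaphthalene | CC1(C)[C@H](Br)CC[C@]1(C)C1=CC[C@]2(C)C(Br)=CC[C@@](C)(O[Si](C)(C)C(C)(C)C)C2=C1 | intermediate
22 | (2R,4aR,5R,8aS)-8-bromo-3-[(1R,3R)-3-bromo-1,2,2-trimethylcyclopentyl]-5-(tert-butyldimethylsilyloxy)-5,8a-dimethyl-1,2,4a,5,6,8a-hexahydro-2,4a-epidioxynaphthalene (peroxide bridge on the β face) | CC1(C)[C@H](Br)CC[C@]1(C)C1=C[C@@]23OO[C@@H]1C[C@]2(C)C(Br)=CC[C@@]3(C)O[Si](C)(C)C(C)(C)C | intermediate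
23 | (4aR,5R,8aS)-8-bromo-3-[(1R,3R)-3-bromo-1,2,2-trimethylcyclopentyl]-5-(tert-butyldimethylsilyloxy)-4a-hydroxy-5,8a-dimethyl-4a,5,6,8a-tetrahydronaphthalen-2(1H)-one | CC1(C)[C@H](Br)CC[C@]1(C)C1=C[C@]2(O)[C@](C)(O[Si](C)(C)C(C)(C)C)CC=C(Br)[C@@]2(C)CC1=O | intermediate
24 | (4aR,5R,8S,8aS)-8-bromo-3-[(1R,3R)-3-bromo-1,2,2-trimethylcyclopentyl]-5-(tert-butyldimethylsilyloxy)-4a-hydroxy-5,8a-dimethyl-4a,5,6,7,8,8a-hexahydronaphthalen-2(1H)-one | CC1(C)[C@H](Br)CC[C@]1(C)C1=C[C@]2(O)[C@](C)(O[Si](C)(C)C(C)(C)C)CC[C@H](Br)[C@@]2(C)CC1=O | intermediate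
25 | (4aR,5R,8S,8aS)-8-bromo-3-[(1R,3R)-3-bromo-1,2,2-trimethylcyclopentyl]-4a,5-dihydroxy-5,8a-dimethyl-4a,5,6,7,8,8a-hexahydronaphthalen-2(1H)-one | CC1(C)[C@H](Br)CC[C@]1(C)C1=C[C@]2(O)[C@](C)(O)CC[C@H](Br)[C@@]2(C)CC1=O | target

**Step count**

Total: 20 steps. Longest linear sequence: 14 steps (steps 7–13, then 14–20).

**Steps most likely to fail**

1. Step 14. Homo-trimerisation of the terminal alkynes may outrun the cross-cycloaddition, the six-membered oxidative cyclisation onto the 1,1-disubstituted alkene may not take place, or alkyne 8 may insert in the reverse orientation and place the cyclopentyl group at C2. The fallback sets out from 8 and 16 and comes back at 17, forming the same three bonds one after another by known reactions.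
   - Markovnikov hydration of 8 (Ph3PAuCl/AgOTf, MeOH/H2O) should give 1-[(1S,3R)-3-bromo-1,2,2-trimethylcyclopentyl]ethan-1-one F1.
   - Its only enolate is trapped (KHMDS, PhNTf2, THF, −78 °C) as 1-[(1S,3R)-3-bromo-1,2,2-trimethylcyclopentyl]ethenyl trifluoromethanesulfonate F2.
   - Sonogashira coupling of F2 with the terminal alkyne of 16 (Pd(PPh3)4, CuI, iPr2NH, THF, 40 °C) makes the C3–C4 bond and gives (5R,8S)-2-[(1R,3R)-3-bromo-1,2,2-trimethylcyclopentyl]-5-(tert-butyldimethylsilyloxy)-5,9-dimethyl-8-(triethylsilyloxy)deca-1,9-dien-3-yne F3.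
   - A Trost-type palladium hydride cycloisomerisation of F3 (Pd2(dba)3·CHCl3, P(o-tol)3, AcOH, benzene, 70 °C) then adds H–Pd across C4≡C4a, carbopalladates the 1,1-disubstituted alkene in the 6-exo mode (C4a–C8a, ring B), lets the neopentyl palladium at C1 add to the C2 terminus of the diene (C1–C2, ring A) and ends by β-hydride elimination from C2, giving 17.

2. Step 19. The C3=C4 enone alkene may be hydrogenated as well, or bromine may be lost by β-bromide elimination from an alkyl–iridium intermediate. The fallback sets out from 23 and comes back at 24, accepting over-reduction and restoring the enone afterwards.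
   - Hydrogen-atom-transfer hydrogenation (Mn(dpm)3, PhSiH3, tBuOOH, iPrOH, rt) reduces both alkenes without cleaving C–Br; the α-bromo radical at C8 takes its hydrogen axially on the β face, leaving the equatorial bromide. This gives (4aR,5R,8S,8aS)-8-bromo-3-[(1R,3R)-3-bromo-1,2,2-trimethylcyclopentyl]-5-(tert-butyldimethylsilyloxy)-4a-hydroxy-5,8a-dimethyloctahydronaphthalen-2(1H)-one F4 (C3 epimers).
   - IBX dehydrogenation (DMSO, 70 °C) can only reinstall the C3=C4 double bond, because C1 lies next to quaternary C8a, and gives 24.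

3. Step 17. NBS may brominate the electron-rich ring A diene, or the cationic loss of N2 next to quaternary C8a may trigger a 1,2-shift. The fallback sets out from 19 and comes back at 21 without electrophilic bromine.
   - Enolisation toward C7, the only side with α-hydrogens (KHMDS, PhNTf2, THF, −78 °C), gives (5R,8aS)-3-[(1R,3R)-3-bromo-1,2,2-trimethylcyclopentyl]-5-(tert-butyldimethylsilyloxy)-5,8a-dimethyl-1,5,6,8a-tetrahydronaphthalen-8-yl trifluoromethanesulfonate F5.
   - Palladium-catalysed exchange of triflate for bromide (Pd2(dba)3, t-BuBrettPhos, KBr, KF, 1,4-dioxane, heat) gives 21.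

Further compounds
F1 | step 14 | 1-[(1S,3R)-3-bromo-1,2,2-trimethylcyclopentyl]ethan-1-one | CC1(C)[C@H](Br)CC[C@]1(C)C(C)=O
F2 | step 14 | 1-[(1S,3R)-3-bromo-1,2,2-trimethylcyclopentyl]ethenyl trifluoromethanesulfonate | CC1(C)[C@H](Br)CC[C@]1(C)C(=C)OS(=O)(=O)C(F)(F)F
F3 | step 14 | (5R,8S)-2-[(1R,3R)-3-bromo-1,2,2-trimethylcyclopentyl]-5-(tert-butyldimethylsilyloxy)-5,9-dimethyl-8-(triethylsilyloxy)deca-1,9-dien-3-yne | CC1(C)[C@H](Br)CC[C@]1(C)C(=C)C#C[C@](C)(O[Si](C)(C)C(C)(C)C)CC[C@H](O[Si](CC)(CC)CC)C(C)=C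
F4 | step 19 | (4aR,5R,8S,8aS)-8-bromo-3-[(1R,3R)-3-bromo-1,2,2-trimethylcyclopentyl]-5-(tert-butyldimethylsilyloxy)-4a-hydroxy-5,8a-dimethyloctahydronaphthalen-2(1H)-one (C3 epimers) | CC1(C)[C@H](Br)CC[C@]1(C)C1C[C@]2(O)[C@](C)(O[Si](C)(C)C(C)(C)C)CC[C@H](Br)[C@@]2(C)CC1=O
F5 | step 17 | (5R,8aS)-3-[(1R,3R)-3-bromo-1,2,2-trimethylcyclopentyl]-5-(tert-butyldimethylsilyloxy)-5,8a-dimethyl-1,5,6,8a-tetrahydronaphthalen-8-yl trifluoromethanesulfonate | CC1(C)[C@H](Br)CC[C@]1(C)C1=CC[C@]2(C)C(OS(=O)(=O)C(F)(F)F)=CC[C@@](C)(O[Si](C)(C)C(C)(C)C)C2=C1
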